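## Plan

1. **Cuts, in retrosynthetic order.**
   - O1'–C2' and C4'–C4a' of the eastern pyran (aryl propargyl ether, Claisen cascade).
   - The two C–H bonds that separate CH(CH3) from C(=CH2).
   - C3=C4 and C=CH2 of the resulting diene (enyne metathesis).
   - The alkyne–aryl bond (Sonogashira).
2. **Enabling feature.** The methyl carbon, the stereogenic carbon, C3 and C4 of the acetyl-bearing western chromene form one four-carbon chain. Written as the diene CH2=C(Ar)–C3=C4, this chain is what remains when a vinyl group on C4a reacts with an aryl alkyne attached through O1–C2(CH3)2.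
3. **Fragments.** The western terminal alkyne comes from 2,4-dihydroxy-6-methoxyacetophenone by C3 formylation, 4-O-propargylation and methylenation. The eastern aryl iodide comes from 3,5-dimethoxyphenol by silylation, lithiation between the methoxy groups and iodination.
4. **Forward order.** The fragments are joined, and the western pyran closes by metathesis. The stereocentre is then set. The eastern pyran closes last, so its disubstituted alkene never meets ruthenium or hydrogen.
5. **Stereochemistry.** The single (S) centre comes from catalyst-controlled, face-selective hydrogenation of the 1,1-disubstituted alkene with a chiral iridium P,N complex. No later step touches that C–H bond.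

Key step: step 7

Assumption: the sense of induction of the iridium catalyst on this diene cannot be read safely from quadrant models. The ligand is therefore written as its (4S,5S) form, and a pilot run with assignment of configuration decides whether this form or the equally available (4R,5R) antipode delivers the (S) centre.

## Route

Step 1
Reactants: 1 2,4-dihydroxy-6-methoxyacetophenone
Product: 3 3-acetyl-2,6-dihydroxy-4-methoxybenzaldehyde, via aryl iminium chloride 2 (not isolated)
Conditions: POCl3 (1.1 equiv), DMF (1.2 equiv), EtOAc, 0 °C to rt; then H2O, rt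
Reagents that add atoms: N,N-dimethylformamide CN(C)C=O; water O
Why: Vilsmeier–Haack formylation, in which the chloroiminium ion should attack C3 (ortho to both free hydroxyls, para to the methoxy group, less crowded than C5), while one equivalent of reagent at or below room temperature leaves the methyl ketone out of the competing 3-formylchromone pathway.

Step 2
Reactants: 3 3-acetyl-2,6-dihydroxy-4-methoxybenzaldehyde; 4 3-chloro-3-methylbut-1-yne
Product: 5 3-acetyl-2-hydroxy-4-methoxy-6-[(2-methylbut-3-yn-2-yl)oxy]benzaldehyde
Conditions: CuCl2·2H2O (1 mol %), DBU, MeCN, 0 °C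
Reagents that add atoms: none
Why: Copper-catalysed propargylic etherification through a copper allenylidene, in which the more acidic and accessible hydroxyl para to the acetyl group reacts while the hydroxyl between the two carbonyl groups is hydrogen-bonded, shielded and stays free.

Step 3
Reactants: 5 3-acetyl-2-hydroxy-4-methoxy-6-[(2-methylbut-3-yn-2-yl)oxy]benzaldehyde
Product: 6 1-{2-hydroxy-6-methoxy-4-[(2-methylbut-3-yn-2-yl)oxy]-3-vinylphenyl}ethanone
Conditions: MePPh3Br (2.5 equiv), KOtBu (2.4 equiv), THF, 0 °C to rt; aq NH4Cl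
Reagents that add atoms: methyltriphenylphosphonium bromide C[P+](c1ccccc1)(c1ccccc1)c1ccccc1.[Br-]
Why: Wittig methylenation, in which the first equivalent of ylide only deprotonates the phenol, the excess converts the aldehyde, and the di-ortho-substituted, phenoxide-conjugated methyl ketone is too hindered and electron-rich to compete.

Step 4
Reactants: 7 3,5-dimethoxyphenol
Product: 8 (3,5-dimethoxyphenoxy)triisopropylsilane
Conditions: TIPSCl, imidazole, DMF, rt
Reagents that add atoms: chlorotriisopropylsilane CC(C)[Si](Cl)(C(C)C)C(C)C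
Why: Standard phenol silylation, giving a bulky silyl ether that tolerates butyllithium, amine bases, ruthenium carbenes and hydrogenation and is a poor director for lithiation.

Step 5
Reactants: 8 (3,5-dimethoxyphenoxy)triisopropylsilane
Product: 10 (4-iodo-3,5-dimethoxyphenoxy)triisopropylsilane, via aryllithium 9 (not isolated)
Conditions: n-BuLi, THF, 0 °C to rt; then I2, −78 °C to rt
Reagents that add atoms: iodine II
Why: Directed ortho-metalation, in which the carbon between the two methoxy groups is activated by double coordination, the carbons next to the bulky silyloxy group are shielded, and iodine traps the aryllithium at that position.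

Step 6
Reactants: 6 1-{2-hydroxy-6-methoxy-4-[(2-methylbut-3-yn-2-yl)oxy]-3-vinylphenyl}ethanone; 10 (4-iodo-3,5-dimethoxyphenoxy)triisopropylsilane
Product: 11 1-{4-[(4-(2,6-dimethoxy-4-triisopropylsilyloxyphenyl)-2-methylbut-3-yn-2-yl)oxy]-2-hydroxy-6-methoxy-3-vinylphenyl}ethanone
Conditions: Pd(PPh3)4 (5 mol %), CuI (10 mol %), Et3N, DMF, 50 °C, degassed
Reagents that add atoms: none
Why: Sonogashira coupling of a terminal alkyne with a 2,6-dimethoxyaryl iodide, run at a temperature below the onset of the aryl propargyl ether Claisen shift and under which the crowded styrene should not enter a Heck reaction.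

Step 7
Reactants: 11 1-{4-[(4-(2,6-dimethoxy-4-triisopropylsilyloxyphenyl)-2-methylbut-3-yn-2-yl)oxy]-2-hydroxy-6-methoxy-3-vinylphenyl}ethanone
Product: 12 1-{3-[1-(2,6-dimethoxy-4-triisopropylsilyloxyphenyl)vinyl]-5-hydroxy-7-methoxy-2,2-dimethyl-2H-chromen-6-yl}ethanone
Conditions: second-generation Grubbs catalyst RuCl2(H2IMes)(PCy3)(=CHPh) (10 mol %), ethene (1 atm), toluene (0.01 M), 70 °C
Reagents that add atoms: none
Why: The catalyst exchanges its benzylidene for the only monosubstituted alkene of 11, and the new ruthenium carbene carbon (future C4) bonds to the alkyne carbon next to the quaternary centre (future C3); the ruthenacyclobutene then opens to a vinylcarbene on the aryl-bearing carbon, which takes a methylene from ethene or from the next styrene and leaves as C(=CH2)Ar. The closest known reaction type is the ring-closing enyne metathesis of ortho-vinylaryl propargyl ethers to 3-vinyl-2H-chromenes. The western pyran closes in the exo mode with one alkyne carbon inside the six-membered ring and one outside, whereas endo closure would place both in a seven-membered benzoxepine. No stereocentre is formed. The step needs ene-first initiation, exo closure and no intermolecular attack of ruthenium methylidene on the alkyne, and these are secured because the alkyne is flanked by a quaternary carbon and a 2,6-dimethoxyaryl ring and so reacts only intramolecularly, while the gem-dimethyl group compresses the O1–C2 tether and holds the alkyne near the carbene. The chelated phenol, aryl ketone and silyl ether are inert to the catalyst, and both alkenes of 12 are too hindered for secondary metathesis.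

Step 8
Reactants: 12 1-{3-[1-(2,6-dimethoxy-4-triisopropylsilyloxyphenyl)vinyl]-5-hydroxy-7-methoxy-2,2-dimethyl-2H-chromen-6-yl}ethanone
Product: 13 1-{3-[(1S)-1-(2,6-dimethoxy-4-triisopropylsilyloxyphenyl)ethyl]-5-hydroxy-7-methoxy-2,2-dimethyl-2H-chromen-6-yl}ethanone
Conditions: [Ir(cod)((4S,5S)-Cy2-ThrePHOX)]BArF (2 mol %; threonine-derived dicyclohexylphosphinite–oxazoline, BArF = tetrakis[3,5-bis(trifluoromethyl)phenyl]borate), H2 (1 bar), CH2Cl2, 0 °C to rt, stopped after one equivalent of H2
Reagents that add atoms: none
Why: Proposed new method: the cationic iridium dihydride should bind only the terminal =CH2 end of the diene, because C3=C4 is trisubstituted and wedged between the quaternary C2 and the benzo ring, so uptake should stop after one equivalent at low pressure. Migratory insertion and reductive elimination deliver both hydrogens to one face, and the chiral pocket should tell apart the 2,6-dimethoxyaryl ring (forced perpendicular to the alkene plane) from the chromenyl group. The alkene carries no allylic C–H, so the terminal-to-internal isomerisation that usually erodes selectivity is impossible. The closest known reaction types are the iridium P,N-catalysed asymmetric hydrogenation of unfunctionalised 1,1-disubstituted terminal alkenes, including 1,1-diarylethenes with one ortho-substituted ring, and the regioselective monohydrogenation of dienes with the same catalyst family. Its use on the terminal end of a conjugated 2-aryl-1,3-diene is new.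

Step 9
Reactants: 13 1-{3-[(1S)-1-(2,6-dimethoxy-4-triisopropylsilyloxyphenyl)ethyl]-5-hydroxy-7-methoxy-2,2-dimethyl-2H-chromen-6-yl}ethanone
Product: 14 1-{5-hydroxy-3-[(1S)-1-(4-hydroxy-2,6-dimethoxyphenyl)ethyl]-7-methoxy-2,2-dimethyl-2H-chromen-6-yl}ethanone
Conditions: TBAF, AcOH (1:1), THF, 0 °C
Reagents that add atoms: none
Why: Fluoride-induced cleavage of the aryl silyl ether, buffered with acetic acid so that the medium stays near neutral and the benzylic-allylic C–H of the stereocentre is not at risk.

Step 10
Reactants: 14 1-{5-hydroxy-3-[(1S)-1-(4-hydroxy-2,6-dimethoxyphenyl)ethyl]-7-methoxy-2,2-dimethyl-2H-chromen-6-yl}ethanone; 4 3-chloro-3-methylbut-1-yne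
Product: 15 1-{3-[(1S)-1-(2,6-dimethoxy-4-[(2-methylbut-3-yn-2-yl)oxy]phenyl)ethyl]-5-hydroxy-7-methoxy-2,2-dimethyl-2H-chromen-6-yl}ethanone
Conditions: CuCl2·2H2O (1 mol %), DBU, MeCN, 0 °C
Reagents that add atoms: none
Why: The same copper-catalysed propargylic etherification as in step 2, selective for the free eastern phenol because the western hydroxyl is tied to the acetyl group by a hydrogen bond and flanked on both sides.

Step 11
Reactants: 15 1-{3-[(1S)-1-(2,6-dimethoxy-4-[(2-methylbut-3-yn-2-yl)oxy]phenyl)ethyl]-5-hydroxy-7-methoxy-2,2-dimethyl-2H-chromen-6-yl}ethanone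
Product: 18 1-{3-[(1S)-1-(5,7-dimethoxy-2,2-dimethyl-2H-chromen-6-yl)ethyl]-5-hydroxy-7-methoxy-2,2-dimethyl-2H-chromen-6-yl}ethanone (target CNP0303487.1), via ortho-allenylphenol 16 (not isolated), via ortho-quinone methide 17 (not isolated)
Conditions: xylenes, 140 °C
Reagents that add atoms: none
Why: Aromatic propargyl Claisen cascade, in which a [3,3] shift to either of the two equivalent ortho carbons followed by enolisation gives 16, a 1,5-hydrogen shift gives 17, and an oxa-6π electrocyclisation closes the eastern pyran without involving any bond at the stereocentre.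

## Compound list

| No. | Name | SMILES | Role |
|---|---|---|---|
| 1 | 2,4-dihydroxy-6-methoxyacetophenone | CC(=O)c1c(O)cc(O)cc1OC | starting material |
| 2 | (3-acetyl-2,6-dihydroxy-4-methoxybenzylidene)dimethyliminium chloride | COc1cc(O)c(C=[N+](C)C)c(O)c1C(C)=O.[Cl-] | intermediate |
| 3 | 3-acetyl-2,6-dihydroxy-4-methoxybenzaldehyde | COc1cc(O)c(C=O)c(O)c1C(C)=O | intermediate |
| 4 | 3-chloro-3-methylbut-1-yne | CC(C)(Cl)C#C | starting material |
| 5 | 3-acetyl-2-hydroxy-4-methoxy-6-[(2-methylbut-3-yn-2-yl)oxy]benzaldehyde | COc1cc(OC(C)(C)C#C)c(C=O)c(O)c1C(C)=O | intermediate |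
| 6 | 1-{2-hydroxy-6-methoxy-4-[(2-methylbut-3-yn-2-yl)oxy]-3-vinylphenyl}ethanone | COc1cc(OC(C)(C)C#C)c(C=C)c(O)c1C(C)=O | intermediate |
| 7 | 3,5-dimethoxyphenol | COc1cc(O)cc(OC)c1 | starting material |
| 8 | (3,5-dimethoxyphenoxy)triisopropylsilane | COc1cc(OC)cc(O[Si](C(C)C)(C(C)C)C(C)C)c1 | intermediate |
| 9 | [2,6-dimethoxy-4-(triisopropylsilyloxy)phenyl]lithium | COc1cc(O[Si](C(C)C)(C(C)C)C(C)C)cc(OC)c1[Li] | intermediate |
| 10 | (4-iodo-3,5-dimethoxyphenoxy)triisopropylsilane | COc1cc(O[Si](C(C)C)(C(C)C)C(C)C)cc(OC)c1I | intermediate |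
| 11 | 1-{4-[(4-(2,6-dimethoxy-4-triisopropylsilyloxyphenyl)-2-methylbut-3-yn-2-yl)oxy]-2-hydroxy-6-methoxy-3-vinylphenyl}ethanone | COc1cc(OC(C)(C)C#Cc2c(OC)cc(O[Si](C(C)C)(C(C)C)C(C)C)cc2OC)c(C=C)c(O)c1C(C)=O | intermediate |
| 12 | 1-{3-[1-(2,6-dimethoxy-4-triisopropylsilyloxyphenyl)vinyl]-5-hydroxy-7-methoxy-2,2-dimethyl-2H-chromen-6-yl}ethanone | COc1cc2c(c(O)c1C(C)=O)C=C(C(=C)c1c(OC)cc(O[Si](C(C)C)(C(C)C)C(C)C)cc1OC)C(C)(C)O2 | intermediate |
| 13 | 1-{3-[(1S)-1-(2,6-dimethoxy-4-triisopropylsilyloxyphenyl)ethyl]-5-hydroxy-7-methoxy-2,2-dimethyl-2H-chromen-6-yl}ethanone | COc1cc2c(c(O)c1C(C)=O)C=C([C@H](C)c1c(OC)cc(O[Si](C(C)C)(C(C)C)C(C)C)cc1OC)C(C)(C)O2 | intermediate |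
| 14 | 1-{5-hydroxy-3-[(1S)-1-(4-hydroxy-2,6-dimethoxyphenyl)ethyl]-7-methoxy-2,2-dimethyl-2H-chromen-6-yl}ethanone | COc1cc2c(c(O)c1C(C)=O)C=C([C@H](C)c1c(OC)cc(O)cc1OC)C(C)(C)O2 | intermediate |
| 15 | 1-{3-[(1S)-1-(2,6-dimethoxy-4-[(2-methylbut-3-yn-2-yl)oxy]phenyl)ethyl]-5-hydroxy-7-methoxy-2,2-dimethyl-2H-chromen-6-yl}ethanone | COc1cc2c(c(O)c1C(C)=O)C=C([C@H](C)c1c(OC)cc(OC(C)(C)C#C)cc1OC)C(C)(C)O2 | intermediate |
| 16 | 1-{5-hydroxy-3-[(1S)-1-(4-hydroxy-2,6-dimethoxy-3-(3-methylbuta-1,2-dienyl)phenyl)ethyl]-7-methoxy-2,2-dimethyl-2H-chromen-6-yl}ethanone | COc1cc2c(c(O)c1C(C)=O)C=C([C@H](C)c1c(OC)cc(O)c(C=C=C(C)C)c1OC)C(C)(C)O2 | intermediate |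
| 17 | (Z)-ortho-quinone methide: 4-[(1S)-1-(6-acetyl-5-hydroxy-7-methoxy-2,2-dimethyl-2H-chromen-3-yl)ethyl]-3,5-dimethoxy-6-(3-methylbut-2-enylidene)cyclohexa-2,4-dienone | COc1cc2c(c(O)c1C(C)=O)C=C([C@H](C)C1=C(OC)/C(=C/C=C(C)C)C(=O)C=C1OC)C(C)(C)O2 | intermediate |
| 18 | 1-{3-[(1S)-1-(5,7-dimethoxy-2,2-dimethyl-2H-chromen-6-yl)ethyl]-5-hydroxy-7-methoxy-2,2-dimethyl-2H-chromen-6-yl}ethanone | COc1cc2c(c(O)c1C(C)=O)C=C([C@H](C)c1c(OC)cc3c(c1OC)C=CC(C)(C)O3)C(C)(C)O2 | target |

## Step count and risks

- **Total step count:** 11.
- **Longest linear sequence:** 9 steps (steps 1, 2, 3, 6, 7, 8, 9, 10, 11, from compound 1).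

**First risk, step 8.**
- What may go wrong: facial discrimination may be poor because both substituents on the prochiral carbon are bulky sp2 groups. Hydrogen may also add further to C3=C4, or across the ends of the diene.
- Fallback: catalytic induction is replaced by resolution, setting out from 12. Non-stereoselective hydrogenation of the terminal alkene with RhCl(PPh3)3 and H2 in benzene–ethanol should give the racemic ethyl-bridged silyl ether F1. TBAF buffered with acetic acid should release the racemic ethyl-bridged diphenol F2. Preparative chromatography on a cellulose tris(3,5-dimethylphenylcarbamate) phase separates the enantiomers. The (S) enantiomer is 14, where the route resumes.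

**Second risk, step 7.**
- What may go wrong: the substrate-derived ruthenium benzylidene may fail to engage an alkyne shielded on both sides. Alternatively, the aryl-substituted vinylcarbene may rest as a chelate with an ortho-methoxy oxygen, so that turnover stops.
- Fallback: the ring closure is kept, but the aryl group is brought in afterwards, setting out from 6. Dehydrogenative C–H borylation of the terminal alkyne (pinacolborane, (CAAC)CuOTf, Et3N, benzene, rt) should give the alkynyl pinacolboronate F3. A further equivalent of borane is taken up by the phenol and lost again on work-up. Ring-closing enyne metathesis of alkynylboronates with RuCl2(H2IMes)(PCy3)(=CHPh) is known. The boron substituent is flat and non-chelating, and the reaction should give the 3-(1-borylvinyl)chromene F4. Suzuki–Miyaura coupling of F4 with iodide 10 (Pd(OAc)2, SPhos, K3PO4, THF–H2O, 50 °C) returns to the route at 12.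

**Third risk, step 1.**
- What may go wrong: the chloroiminium ion may attack C5 in competition with C3, or it may consume the methyl ketone and start chromone formation.
- Fallback: the order is changed so that only one phenol is left to direct the formyl group, setting out from 1 and 4. Copper-catalysed etherification (CuCl2·2H2O, DBU, MeCN, 0 °C) of the non-chelated 4-hydroxyl should give the 4-O-(1,1-dimethylpropargyl) acetophenone F5. Magnesium-mediated ortho-formylation (Casnati–Skattebøl conditions: MgCl2, Et3N, paraformaldehyde, THF, reflux) delivers the aldehyde only next to a free phenol. In F5 the single open ortho carbon is C3. This comes back to the route at 5.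

Further compounds
F1 | step 8 | racemic 1-{3-[1-(2,6-dimethoxy-4-triisopropylsilyloxyphenyl)ethyl]-5-hydroxy-7-methoxy-2,2-dimethyl-2H-chromen-6-yl}ethanone | COc1cc2c(c(O)c1C(C)=O)C=C(C(C)c1c(OC)cc(O[Si](C(C)C)(C(C)C)C(C)C)cc1OC)C(C)(C)O2
F2 | step 8 | racemic 1-{5-hydroxy-3-[1-(4-hydroxy-2,6-dimethoxyphenyl)ethyl]-7-methoxy-2,2-dimethyl-2H-chromen-6-yl}ethanone | COc1cc2c(c(O)c1C(C)=O)C=C(C(C)c1c(OC)cc(O)cc1OC)C(C)(C)O2
F3 | step 7 | 1-{2-hydroxy-6-methoxy-4-[(2-methyl-4-(4,4,5,5-tetramethyl-1,3,2-dioxaborolan-2-yl)but-3-yn-2-yl)oxy]-3-vinylphenyl}ethanone | COc1cc(OC(C)(C)C#CB2OC(C)(C)C(C)(C)O2)c(C=C)c(O)c1C(C)=O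
F4 | step 7 | 1-{5-hydroxy-7-methoxy-2,2-dimethyl-3-[1-(4,4,5,5-tetramethyl-1,3,2-dioxaborolan-2-yl)vinyl]-2H-chromen-6-yl}ethanone | COc1cc2c(c(O)c1C(C)=O)C=C(C(=C)B1OC(C)(C)C(C)(C)O1)C(C)(C)O2
F5 | step 1 | 1-{2-hydroxy-6-methoxy-4-[(2-methylbut-3-yn-2-yl)oxy]phenyl}ethanone | COc1cc(OC(C)(C)C#C)cc(O)c1C(C)=O
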